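**Strategy.** The target is cut between C2 of the tetrahydrofuran ring (ring A: O1, C2–C5) and the 3,4-dimethoxyphenyl ring. C2 is benzylic and bound to O1, that is, a masked aldehyde carbon. The cis pair C3–CH2OH/C4–C(=O) can be tied into a temporary γ-lactone (ring B). The precursor is a monocyclic lactone carrying C2 as a dimethyl acetal and C5 as a silyl ether. With TMSOTf and plain veratrole, one operation closes ring A and generates a cup-shaped bicyclic oxocarbenium ion. Para-selective Friedel–Crafts attack on its convex face then sets the aryl–C2 bond and the C2 stereocentre. Aryllithium opening of ring B finally unveils the ketone and CH2OH.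

Key step: step 4

Numbering used throughout: ring A = O1, C2 (aryl-bearing), C3 (CH2OH-bearing), C4 (aroyl-bearing), C5 (CH2). The target is (2S,3R,4R), that is, 2,3-trans and 3,4-cis.

Assumption: the prolinol silyl ether catalyst follows the usual steric-shielding model, with the electrophile entering anti to the CPh2(OTMS) group. On that model the (S)-catalyst gives the (R)-aldehyde.

**Step 1**
Reactants: 1 methyl 4-oxobutanoate; 2 formaldehyde (37% aqueous)
Product: 4 (R)-4-(dimethoxymethyl)dihydrofuran-2(3H)-one, via hydroxy aldehyde 3 (not isolated)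
Conditions: (S)-α,α-diphenylprolinol trimethylsilyl ether (10 mol %), pH 7 phosphate buffer, toluene, rt; organic phase, then HC(OMe)3, TsOH·H2O (5 mol %), MeOH, rt, concentrate
Reagents that add atoms: trimethyl orthoformate, COC(OC)OC
Why: Enamine-catalysed cross-aldol reaction (organocatalytic α-hydroxymethylation of an aldehyde): formaldehyde attacks the E-enamine of 1 on the face remote from the CPh2(OTMS) group, which sets C3 as R, and the immediate acid-catalysed acetalisation and lactonisation lock the labile β-hydroxy aldehyde 3 as a non-enolisable acetal.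

**Step 2**
Reactants: 4 (R)-4-(dimethoxymethyl)dihydrofuran-2(3H)-one; 5 methyl formate
Product: 7 (4R)-3-{[(tert-butyldimethylsilyl)oxy]methylidene}-4-(dimethoxymethyl)dihydrofuran-2(3H)-one (E/Z mixture), via sodium enolate 6 (not isolated)
Conditions: NaH, HCO2Me, THF, 0 °C → rt; evaporate volatiles; TBSCl, DMF, 0 °C
Reagents that add atoms: tert-butyldimethylsilyl chloride, CC(C)(C)[Si](C)(C)Cl
Why: Crossed Claisen condensation (α-formylation of a lactone) at the only acidic position, C4, followed by O-silylation of the hard enolate oxygen, brings in C5 as a planar C4=C5 enol ether, while C3 cannot epimerise because none of its neighbours is a carbonyl carbon.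

**Step 3**
Reactants: 7 (4R)-3-{[(tert-butyldimethylsilyl)oxy]methylidene}-4-(dimethoxymethyl)dihydrofuran-2(3H)-one
Product: 8 (3R,4R)-3-{[(tert-butyldimethylsilyl)oxy]methyl}-4-(dimethoxymethyl)dihydrofuran-2(3H)-one (cis)
Conditions: H2 (4 atm), 5% Rh/Al2O3, EtOAc, rt
Reagents that add atoms: none
Why: Heterogeneous syn hydrogenation of an α-alkylidene-γ-butyrolactone: the bulky dimethoxymethyl group on C3 shields one face of the flat ring, hydrogen reaches C4 from the other face, and the CH2OTBS group is pushed cis to the acetal, which sets C4 as R.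

**Step 4**
Reactants: 8 (3R,4R)-3-{[(tert-butyldimethylsilyl)oxy]methyl}-4-(dimethoxymethyl)dihydrofuran-2(3H)-one; 9 veratrole (1,2-dimethoxybenzene)
Product: 12 (1R,5R,6S)-6-(3,4-dimethoxyphenyl)-3,7-dioxabicyclo[3.3.0]octan-2-one, via bicyclic methyl acetal 10 (not isolated), via oxocarbenium triflate 11 (not isolated)
Conditions: veratrole (3 equiv), TMSOTf (1.1 equiv), 4 Å MS, CH2Cl2, −78 → −20 °C
Reagents that add atoms: none
Why: TMSOTf ionises the dimethyl acetal at C2, the silyl ether oxygen on C5 captures the cation (5-exo-trig closure of ring A, giving methyl acetal 10), and a second ionisation gives the cis-fused bicyclic oxocarbenium ion 11, which is attacked by C4 of veratrole and rearomatises. The closest known reaction type is the Lewis-acid-promoted Friedel–Crafts C-arylation of furanosyl and furofuran lactol acetals by methoxyarenes (aryl C-glycosidation). C2 is the only new stereocentre: ring B blocks the concave face, so the arene enters on the convex face, anti to the C3–CH2O bond, and gives the 2,3-trans (6-exo, S) product, while any endo isomer can drain to the more stable exo isomer through reversible benzylic C2–O1 ionisation. Regioselectivity in the arene is innate, para to one methoxy group, and delivers the 3,4-dimethoxyphenyl pattern. The acetal is the only ionisable group because the lactone is inert, and C3 and C4 stay fixed because C4 is not enolised by the Lewis acid and only the cis-fused bicycle can close. A second arylation at C2 is held back by the low temperature and a prompt quench.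

**Step 5**
Reactants: 12 (1R,5R,6S)-6-(3,4-dimethoxyphenyl)-3,7-dioxabicyclo[3.3.0]octan-2-one; 13 5-bromo-1,2,3-trimethoxybenzene
Product: 16 [(3R,4R,5S)-5-(3,4-dimethoxyphenyl)-4-(hydroxymethyl)tetrahydrofuran-3-yl](3,4,5-trimethoxyphenyl)methanone (target), via aryllithium 14 (not isolated), via lithium hemiketal alkoxide 15 (not isolated)
Conditions: 13, n-BuLi, THF, −78 °C; then 12, THF, −78 °C; sat. aq NH4Cl at −78 °C
Reagents that add atoms: none
Why: Single addition of an aryllithium to a γ-lactone: the bicyclic lithium hemiketal alkoxide 15 persists at −78 °C, which prevents a second addition, and cold protonation releases the aryl ketone and the CH2OH group without touching C2, C3 or the epimerisable C4.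

**Compound list**
1 | methyl 4-oxobutanoate | COC(=O)CCC=O | starting material
2 | formaldehyde | C=O | starting material
3 | methyl (R)-3-formyl-4-hydroxybutanoate | O=C[C@@H](CO)CC(=O)OC | intermediate
4 | (R)-4-(dimethoxymethyl)dihydrofuran-2(3H)-one | COC(OC)[C@@H]1CC(=O)OC1 | intermediate
5 | methyl formate | COC=O | starting material
6 | sodium [(4R)-4-(dimethoxymethyl)-2-oxodihydrofuran-3(2H)-ylidene]methanolate | COC(OC)[C@H]1COC(=O)C1=C[O-].[Na+] | intermediate
7 | (4R)-3-{[(tert-butyldimethylsilyl)oxy]methylidene}-4-(dimethoxymethyl)dihydrofuran-2(3H)-one | COC(OC)[C@H]1COC(=O)C1=CO[Si](C)(C)C(C)(C)C | intermediate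
8 | (3R,4R)-3-{[(tert-butyldimethylsilyl)oxy]methyl}-4-(dimethoxymethyl)dihydrofuran-2(3H)-one | COC(OC)[C@H]1COC(=O)[C@H]1CO[Si](C)(C)C(C)(C)C | intermediate
9 | veratrole (1,2-dimethoxybenzene) | COc1ccccc1OC | starting material
10 | (1R,5R)-6-methoxy-3,7-dioxabicyclo[3.3.0]octan-2-one (both C6 epimers) | COC1OC[C@H](C(=O)OC2)[C@@H]12 | intermediate
11 | (1R,5R)-2-oxo-3,7-dioxabicyclo[3.3.0]oct-6-en-7-ium triflate (oxocarbenium ion) | C1=[O+]C[C@H](C(=O)OC2)[C@@H]12.[O-]S(=O)(=O)C(F)(F)F | intermediate
12 | (1R,5R,6S)-6-(3,4-dimethoxyphenyl)-3,7-dioxabicyclo[3.3.0]octan-2-one | COc1ccc([C@H]2OC[C@H](C(=O)OC3)[C@@H]23)cc1OC | intermediate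
13 | 5-bromo-1,2,3-trimethoxybenzene | COc1cc(Br)cc(OC)c1OC | starting material
14 | (3,4,5-trimethoxyphenyl)lithium | [Li]c1cc(OC)c(OC)c(OC)c1 | intermediate
15 | lithium (1R,5R,6S)-6-(3,4-dimethoxyphenyl)-2-(3,4,5-trimethoxyphenyl)-3,7-dioxabicyclo[3.3.0]octan-2-olate | COc1ccc([C@H]2OC[C@H](C([O-])(c4cc(OC)c(OC)c(OC)c4)OC3)[C@@H]23)cc1OC.[Li+] | intermediate
16 | [(3R,4R,5S)-5-(3,4-dimethoxyphenyl)-4-(hydroxymethyl)tetrahydrofuran-3-yl](3,4,5-trimethoxyphenyl)methanone | COc1ccc([C@H]2OC[C@H](C(=O)c3cc(OC)c(OC)c(OC)c3)[C@@H]2CO)cc1OC | target

Total step count: 5. Longest linear sequence: 5 steps (1 → 4 → 7 → 8 → 12 → 16).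

**Steps most likely to fail**

Step 4. The lactone-deactivated oxocarbenium ion may be captured only sluggishly by the moderately nucleophilic arene. The benzylic C2–O1 bond of the product may also ionise again and lead to a second arylation with ring opening.
- The fallback replaces electrophilic aromatic substitution by a cross-coupling. It sets out from 8 and comes back at 12.
- 8 is cyclised with PPTS in MeOH to the acetal 10, which is isolated this time.
- TMSBr in CH2Cl2 at 0 °C converts 10 into (1R,5R)-6-bromo-3,7-dioxabicyclo[3.3.0]octan-2-one F1, which is used crude.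
- F1 is joined in a Negishi coupling of the aryl C-glycoside type with (3,4-dimethoxyphenyl)zinc iodide F2. F2 is prepared from purchased 4-iodo-1,2-dimethoxybenzene, Zn dust and LiCl in THF.
- The coupling runs under NiCl2·glyme and 4,4′,4″-tri-tert-butylterpyridine in DMF at rt. The C2 radical should be taken up on the convex face and give 12.

Step 3. Facial selectivity in the hydrogen delivery may be poor, or the vinylic silyloxy group may be partly lost by hydrogenolysis.
- The fallback closes ring A first, so that ring strain rather than steric shielding dictates the C4 configuration. It sets out from 7 and comes back at 10.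
- Catalytic TMSOTf (5 mol %) in CH2Cl2 at −78 °C lets the silyl enol ether oxygen capture the ionised acetal. This gives (5R)-6-methoxy-3,7-dioxabicyclo[3.3.0]oct-1(8)-en-2-one F3.
- Hydrogenation of F3 (H2, 5% Rh/Al2O3, EtOAc) can only furnish the cis-fused acetal 10, which is then submitted to the conditions of step 4.

Step 1. The unprotected β-hydroxy aldehyde may lose configuration at C3 by enolisation, or lose its β-oxygen substituent by elimination, before it is acetalised.
- The fallback takes C3 from a resolved acid instead of from catalysis. It sets out from (R)-paraconic acid F4 in place of 1 and 2 and comes back at 4. F4 is purchased, or obtained from the racemic acid by salt resolution with 1-phenylethylamine.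
- Chemoselective reduction of the free acid with BH3·SMe2 in THF at 0 °C gives (S)-4-(hydroxymethyl)dihydrofuran-2(3H)-one F5.
- Oxidation with TEMPO/PhI(OAc)2 in CH2Cl2 gives (R)-5-oxotetrahydrofuran-3-carbaldehyde F6.
- F6 is converted at once with HC(OMe)3 and catalytic TsOH·H2O in MeOH into 4.

**Further compounds**
F1 | step 4 | (1R,5R)-6-bromo-3,7-dioxabicyclo[3.3.0]octan-2-one | BrC1OC[C@H](C(=O)OC2)[C@@H]12
F2 | step 4 | (3,4-dimethoxyphenyl)zinc iodide | COc1ccc([Zn]I)cc1OC
F3 | step 3 | (5R)-6-methoxy-3,7-dioxabicyclo[3.3.0]oct-1(8)-en-2-one | COC1OC=C2C(=O)OC[C@H]12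
F4 | step 1 | (R)-paraconic acid, (R)-5-oxotetrahydrofuran-3-carboxylic acid | OC(=O)[C@@H]1CC(=O)OC1
F5 | step 1 | (S)-4-(hydroxymethyl)dihydrofuran-2(3H)-one | OC[C@@H]1CC(=O)OC1
F6 | step 1 | (R)-5-oxotetrahydrofuran-3-carbaldehyde | O=C[C@@H]1CC(=O)OC1
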